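**Retrosynthetic overview**
1. The target is opened at both exocyclic Z-alkenes: two successive Wittig reactions of the C4 bis-phosphonium salt 17 with two epimeric 6-substituted oxan-3-ones, 15 (OH/isopropenyl cis) and 16 (OH/isopropenyl trans).
2. Each oxan-3-one comes from a γ-lactone by one-carbon ring expansion (sulfoxonium ylide opening, then iridium-carbene O–H insertion); the oxane rings are formed last before coupling.
3. Both cyclopentanols 10 and 11 come from one lactone aldehyde 9 by diastereodivergent intramolecular carbonyl-ene cyclisation; the cyclopentane is the second ring formed.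
4. Lactone 8 (first ring) comes from the key homoaldol: a titanium ester homoenolate adds to the unprotected β-hydroxy aldehyde 5, and chelation sets the C–O stereocentre.
5. Aldehyde 5 comes from organocatalytic α-hydroxymethylation of 6-methylhept-5-enal 3, itself made from hex-5-enal by cross-metathesis.

Assumption: the SMILES is taken literally, so the two cyclopentanol units are epimers at the isopropenyl-bearing carbon (OH/isopropenyl cis in one, trans in the other), and two diastereomeric half-ketones are made and joined one after the other.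

**Route**

Step 1
Reactants: 1 hex-5-enal; 2 2-methylbut-2-ene
Product: 3 6-methylhept-5-enal
Conditions: second-generation Grubbs catalyst RuCl2(=CHPh)(PCy3)(H2IMes) (2 mol%), excess 2 in CH2Cl2, 40 °C
Reagents that add atoms: none
Why: Olefin cross-metathesis of a terminal alkene with excess 2-methylbut-2-ene gives the isopropylidene alkene and propene; no stereocentre is formed.

Step 2
Reactants: 3 6-methylhept-5-enal; 4 formaldehyde (37% aqueous)
Product: 5 (2S)-2-(hydroxymethyl)-6-methylhept-5-enal
Conditions: (R)-α,α-diphenylprolinol trimethylsilyl ether (10 mol%), pH 7 phosphate buffer, toluene, 20 °C; extract, dry, use at once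
Reagents that add atoms: none
Why: Enamine-catalysed cross-aldol with formaldehyde (organocatalytic α-hydroxymethylation), in which the CPh2(OSiMe3) group shields one face of the E-enamine so that the (R)-catalyst is predicted to give the (S)-aldehyde (about 95% ee expected).

Step 3 (key step)
Reactants: 5 (2S)-2-(hydroxymethyl)-6-methylhept-5-enal; 6 (1-ethoxycyclopropoxy)trimethylsilane
Product: 8 (5R)-5-[(2S)-1-hydroxy-6-methylhept-5-en-2-yl]oxolan-2-one, via hydroxy ester 7 (not isolated)
Conditions: 6 (2.5 equiv), TiCl4 (2.5 equiv), CH2Cl2, 0 to 20 °C; Ti(OiPr)4 (1.25 equiv); then 5, −40 to 0 °C; H2O quench; TsOH (cat.), CH2Cl2, 20 °C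
Reagents that add atoms: none
Why: Proposed new method: a hydroxyl-directed homoaldol with a titanium ester homoenolate, in which the free OH of 5 exchanges onto titanium, the aldehyde oxygen closes a six-membered chelate, and the ester β-carbon (normally an acceptor site, here nucleophilic) attacks the aldehyde carbon on the face opposite the homoprenyl chain to give the 4,5-anti adduct 7 (new carbinol centre R), which lactonises to 8; the closest known reactions are the Nakamura–Kuwajima addition of Cl3TiCH2CH2CO2R to aldehydes with lactonisation and chelation-controlled additions of alkyltitanium chlorides to α-substituted β-oxygenated aldehydes, and the isopropoxide ligands are there to take up the OH proton as propan-2-ol and so limit HCl.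

Step 4
Reactants: 8 (5R)-5-[(2S)-1-hydroxy-6-methylhept-5-en-2-yl]oxolan-2-one
Product: 9 (2R)-6-methyl-2-[(2R)-5-oxooxolan-2-yl]hept-5-enal
Conditions: Dess–Martin periodinane (1.3 equiv), CH2Cl2, 0 °C; short filtration, use crude
Reagents that add atoms: none
Why: Dess–Martin oxidation of the primary alcohol under non-basic conditions keeps the labile α-centre and avoids β-elimination of the lactone oxygen (the descriptor changes only because CIP priorities change).

Step 5
Reactants: 9 (2R)-6-methyl-2-[(2R)-5-oxooxolan-2-yl]hept-5-enal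
Product: 10 (5R)-5-[(1S,2S,3R)-2-hydroxy-3-(prop-1-en-2-yl)cyclopentyl]oxolan-2-one
Conditions: Me2AlCl (2.2 equiv), CH2Cl2, −78 °C
Reagents that add atoms: none
Why: Lewis acid-promoted intramolecular (type 1) carbonyl-ene reaction under kinetic control, in which the lactone substituent and the aluminium-bound oxygen sit pseudo-equatorial (OH trans to the lactone-bearing carbon) and the closed six-membered hydrogen transfer from an allylic methyl to oxygen requires oxygen and the alkene terminus syn, giving OH cis to isopropenyl.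

Step 6
Reactants: 9 (2R)-6-methyl-2-[(2R)-5-oxooxolan-2-yl]hept-5-enal
Product: 11 (5R)-5-[(1S,2S,3S)-2-hydroxy-3-(prop-1-en-2-yl)cyclopentyl]oxolan-2-one
Conditions: confined BINOL-derived imidodiphosphoric acid (5 mol%, enantiomer matched to 9), cyclohexane, 25 °C
Reagents that add atoms: none
Why: Brønsted acid-catalysed carbonyl-ene cyclisation by a stepwise path, in which C–C closure goes through the all-pseudo-equatorial arrangement and the counter-anion then removes a methyl proton with no syn requirement, giving the all-trans cyclopentanol (OH trans to both neighbours).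

Step 7
Reactants: 10 (5R)-5-[(1S,2S,3R)-2-hydroxy-3-(prop-1-en-2-yl)cyclopentyl]oxolan-2-one; 12 trimethylsulfoxonium iodide
Product: 13 (5R)-1-[dimethyl(oxo)-λ6-sulfanylidene]-5-hydroxy-5-[(1R,2S,3R)-2-hydroxy-3-(prop-1-en-2-yl)cyclopentyl]pentan-2-one
Conditions: 12 (3 equiv), KOtBu (3 equiv), THF, 65 °C; then 10, 0 to 20 °C
Reagents that add atoms: none
Why: Acyl transfer from the lactone to dimethylsulfoxonium methylide (Corey–Chaykovsky reagent) opens the ring to the stabilised β-keto sulfoxonium ylide without touching any stereocentre (the ring-carbon descriptor changes by CIP priority only).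

Step 8
Reactants: 11 (5R)-5-[(1S,2S,3S)-2-hydroxy-3-(prop-1-en-2-yl)cyclopentyl]oxolan-2-one; 12 trimethylsulfoxonium iodide
Product: 14 (5R)-1-[dimethyl(oxo)-λ6-sulfanylidene]-5-hydroxy-5-[(1R,2S,3S)-2-hydroxy-3-(prop-1-en-2-yl)cyclopentyl]pentan-2-one
Conditions: 12 (3 equiv), KOtBu (3 equiv), THF, 65 °C; then 11, 0 to 20 °C
Reagents that add atoms: none
Why: Same lactone opening by dimethylsulfoxonium methylide as in step 7; no stereocentre is touched.

Step 9
Reactants: 13 (the hydroxy keto sulfoxonium ylide of the cis series)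
Product: 15 (6R)-6-[(1S,2S,3R)-2-hydroxy-3-(prop-1-en-2-yl)cyclopentyl]oxan-3-one
Conditions: [Ir(cod)Cl]2 (2 mol%), 1,2-dichloroethane (0.02 M), 70 °C
Reagents that add atoms: none
Why: Iridium-carbene O–H insertion with the sulfoxonium ylide as diazo surrogate, in which the δ-hydroxyl closes the six-membered ring (insertion by the cyclopentanol OH would need an eight-membered ring) and the C–O stereocentre is retained because its C–O bond is not broken.

Step 10
Reactants: 14 (the hydroxy keto sulfoxonium ylide of the trans series)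
Product: 16 (6R)-6-[(1S,2S,3S)-2-hydroxy-3-(prop-1-en-2-yl)cyclopentyl]oxan-3-one
Conditions: [Ir(cod)Cl]2 (2 mol%), 1,2-dichloroethane (0.02 M), 70 °C
Reagents that add atoms: none
Why: Same iridium-carbene O–H insertion as in step 9; no stereocentre is touched.

Step 11
Reactants: 15 (6R)-6-[(1S,2S,3R)-2-hydroxy-3-(prop-1-en-2-yl)cyclopentyl]oxan-3-one; 17 butane-1,4-diylbis(triphenylphosphonium) dibromide
Product: 18 {(4Z)-4-[(6R)-6-[(1S,2S,3R)-2-hydroxy-3-(prop-1-en-2-yl)cyclopentyl]oxan-3-ylidene]butyl}triphenylphosphonium bromide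
Conditions: 17 (3 equiv), KN(SiMe3)2 (3 equiv), THF, −78 to 0 °C; HMPA, then 15, −78 to 20 °C; chromatography (CH2Cl2/MeOH)
Reagents that add atoms: none
Why: Wittig olefination of an α-alkoxy ketone with an unstabilised ylide (Still-type Z-selective variant), in which the ylide chain ends syn to the ring O–CH2 arm to give the Z alkene, while one equivalent of base per bis-salt and limiting ketone keep the second phosphonium end intact.

Step 12
Reactants: 18 (the cis-series phosphonium bromide); 16 (6R)-6-[(1S,2S,3S)-2-hydroxy-3-(prop-1-en-2-yl)cyclopentyl]oxan-3-one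
Product: 19 (1S,2S,5R)-2-[(2R,5Z)-5-{(4Z)-4-[(6R)-6-[(1S,2S,3S)-2-hydroxy-3-(prop-1-en-2-yl)cyclopentyl]oxan-3-ylidene]butylidene}oxan-2-yl]-5-(prop-1-en-2-yl)cyclopentan-1-ol (target)
Conditions: 18 (1.3 equiv), KN(SiMe3)2 (1.3 equiv), THF/HMPA, −78 °C; then 16, −78 to 20 °C
Reagents that add atoms: none
Why: Second Still-type Wittig olefination of the α-alkoxy ketone gives the second Z alkene by the same preference; the free hydroxyls are far less acidic than the phosphonium α-CH and are tolerated, and minor diastereomers from imperfect ee are removed here.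

**Compound list**
1 | hex-5-enal | C=CCCCC=O | starting material
2 | 2-methylbut-2-ene | CC=C(C)C | starting material
3 | 6-methylhept-5-enal | CC(C)=CCCCC=O | intermediate
4 | formaldehyde | C=O | starting material
5 | (2S)-2-(hydroxymethyl)-6-methylhept-5-enal | CC(C)=CCC[C@H](C=O)CO | intermediate
6 | (1-ethoxycyclopropoxy)trimethylsilane | CCOC1(CC1)O[Si](C)(C)C | starting material
7 | ethyl (4R,5S)-4-hydroxy-5-(hydroxymethyl)-9-methyldec-8-enoate | CC(C)=CCC[C@H]([C@H](O)CCC(=O)OCC)CO | intermediate
8 | (5R)-5-[(2S)-1-hydroxy-6-methylhept-5-en-2-yl]oxolan-2-one | CC(C)=CCC[C@H]([C@H]1CCC(=O)O1)CO | intermediate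
9 | (2R)-6-methyl-2-[(2R)-5-oxooxolan-2-yl]hept-5-enal | CC(C)=CCC[C@H]([C@H]1CCC(=O)O1)C=O | intermediate
10 | (5R)-5-[(1S,2S,3R)-2-hydroxy-3-(prop-1-en-2-yl)cyclopentyl]oxolan-2-one | C=C(C)[C@H]1CC[C@H]([C@H]2CCC(=O)O2)[C@H]1O | intermediate
11 | (5R)-5-[(1S,2S,3S)-2-hydroxy-3-(prop-1-en-2-yl)cyclopentyl]oxolan-2-one | C=C(C)[C@@H]1CC[C@H]([C@H]2CCC(=O)O2)[C@H]1O | intermediate
12 | trimethylsulfoxonium iodide | C[S+](C)(C)=O.[I-] | starting material
13 | (5R)-1-[dimethyl(oxo)-λ6-sulfanylidene]-5-hydroxy-5-[(1R,2S,3R)-2-hydroxy-3-(prop-1-en-2-yl)cyclopentyl]pentan-2-one | C=C(C)[C@H]1CC[C@H]([C@H](O)CCC(=O)C=S(C)(C)=O)[C@H]1O | intermediate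
14 | (5R)-1-[dimethyl(oxo)-λ6-sulfanylidene]-5-hydroxy-5-[(1R,2S,3S)-2-hydroxy-3-(prop-1-en-2-yl)cyclopentyl]pentan-2-one | C=C(C)[C@@H]1CC[C@H]([C@H](O)CCC(=O)C=S(C)(C)=O)[C@H]1O | intermediate
15 | (6R)-6-[(1S,2S,3R)-2-hydroxy-3-(prop-1-en-2-yl)cyclopentyl]oxan-3-one | C=C(C)[C@H]1CC[C@H]([C@H]2CCC(=O)CO2)[C@H]1O | intermediate
16 | (6R)-6-[(1S,2S,3S)-2-hydroxy-3-(prop-1-en-2-yl)cyclopentyl]oxan-3-one | C=C(C)[C@@H]1CC[C@H]([C@H]2CCC(=O)CO2)[C@H]1O | intermediate
17 | butane-1,4-diylbis(triphenylphosphonium) dibromide | [Br-].[Br-].c1ccc(cc1)[P+](CCCC[P+](c1ccccc1)(c1ccccc1)c1ccccc1)(c1ccccc1)c1ccccc1 | starting material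
18 | {(4Z)-4-[(6R)-6-[(1S,2S,3R)-2-hydroxy-3-(prop-1-en-2-yl)cyclopentyl]oxan-3-ylidene]butyl}triphenylphosphonium bromide | C=C(C)[C@H]1CC[C@H]([C@H]2CC/C(=C/CCC[P+](c3ccccc3)(c3ccccc3)c3ccccc3)CO2)[C@H]1O.[Br-] | intermediate
19 | (1S,2S,5R)-2-[(2R,5Z)-5-{(4Z)-4-[(6R)-6-[(1S,2S,3S)-2-hydroxy-3-(prop-1-en-2-yl)cyclopentyl]oxan-3-ylidene]butylidene}oxan-2-yl]-5-(prop-1-en-2-yl)cyclopentan-1-ol (CNP0267443.2) | C=C(C)[C@H]1CC[C@H]([C@H]2CC/C(=C/CC/C=C3/CC[C@H]([C@H]4CC[C@@H](C(=C)C)[C@@H]4O)OC3)CO2)[C@H]1O | target

**Count**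
Total steps: 12. Longest linear sequence: 9 steps (1, 2, 3, 4, 5, 7, 9, 11, 12).

**Three steps most likely to fail, with fallbacks**

Step 3 is the most exposed. Aldehyde 5 can dehydrate or racemise, HCl from titanium chlorides can add to the alkene, and the chelate-controlled face selectivity is untested on a free hydroxy aldehyde. The fallback sets out from 5 and reverses polarity at the aldehyde carbon instead of at the ester: SmI2 (2.5 equiv), methyl acrylate and MeOH in THF at −78 °C generate a samarium ketyl held in a chelate by the free hydroxyl. The ketyl adds to the acrylate β-carbon anti to the homoprenyl chain and gives methyl (4R,5S)-4-hydroxy-5-(hydroxymethyl)-9-methyldec-8-enoate F1, which lactonises on acidic work-up. The fallback comes back to the route at 8.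

Step 6 may fail because the confined acid may not accept the α-branched lactone aldehyde, or may give the cis isomer. The fallback sets out from 9 and replaces the ene reaction by a Prins cyclisation with halide capture. TiCl4 (2.2 equiv) in CH2Cl2 at −78 °C closes the ring through the all-equatorial arrangement, and the tertiary cation is trapped by chloride to give (5R)-5-[(1S,2R,3R)-3-(2-chloropropan-2-yl)-2-hydroxycyclopentyl]oxolan-2-one F2. Dehydrochlorination toward the less hindered methyl group with DBU in toluene at 90 °C then gives the isopropenyl group. The fallback comes back to the route at 11.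

Step 11 carries three risks: mono-olefination of the bis-phosphonium salt may be unselective, the salt is poorly soluble, and Z-selectivity on a cyclic α-alkoxy ketone is not proven. The fallback sets out from 15 and builds the linker one end at a time. Wittig reaction of 15 with the ylide of (4-hydroxybutyl)triphenylphosphonium bromide (2 equiv KN(SiMe3)2, THF/HMPA, −78 °C) gives (4Z)-4-[(6R)-6-[(1S,2S,3R)-2-hydroxy-3-(prop-1-en-2-yl)cyclopentyl]oxan-3-ylidene]butan-1-ol F3. Primary-selective iodination (I2, PPh3, imidazole, 0 °C) gives the iodide (1S,2S,5R)-2-[(2R,5Z)-5-(4-iodobutylidene)oxan-2-yl]-5-(prop-1-en-2-yl)cyclopentan-1-ol F4. Heating with PPh3 in MeCN at 80 °C gives {(4Z)-4-[(6R)-6-[(1S,2S,3R)-2-hydroxy-3-(prop-1-en-2-yl)cyclopentyl]oxan-3-ylidene]butyl}triphenylphosphonium iodide F5. Wittig reaction of F5 with 16 under the step 12 conditions comes back to the route at 19.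

**Further compounds**
F1 | step 3 | methyl (4R,5S)-4-hydroxy-5-(hydroxymethyl)-9-methyldec-8-enoate | CC(C)=CCC[C@H]([C@H](O)CCC(=O)OC)CO
F2 | step 6 | (5R)-5-[(1S,2R,3R)-3-(2-chloropropan-2-yl)-2-hydroxycyclopentyl]oxolan-2-one | CC(C)(Cl)[C@@H]1CC[C@H]([C@H]2CCC(=O)O2)[C@H]1O
F3 | step 11 | (4Z)-4-[(6R)-6-[(1S,2S,3R)-2-hydroxy-3-(prop-1-en-2-yl)cyclopentyl]oxan-3-ylidene]butan-1-ol | C=C(C)[C@H]1CC[C@H]([C@H]2CC/C(=C/CCCO)CO2)[C@H]1O
F4 | step 11 | (1S,2S,5R)-2-[(2R,5Z)-5-(4-iodobutylidene)oxan-2-yl]-5-(prop-1-en-2-yl)cyclopentan-1-ol | C=C(C)[C@H]1CC[C@H]([C@H]2CC/C(=C/CCCI)CO2)[C@H]1O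
F5 | step 11 | {(4Z)-4-[(6R)-6-[(1S,2S,3R)-2-hydroxy-3-(prop-1-en-2-yl)cyclopentyl]oxan-3-ylidene]butyl}triphenylphosphonium iodide | C=C(C)[C@H]1CC[C@H]([C@H]2CC/C(=C/CCC[P+](c3ccccc3)(c3ccccc3)c3ccccc3)CO2)[C@H]1O.[I-]
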